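## Structural features

The target is a 6-oxabicyclo[3.2.2]non-3-ene-2,7-dione. Its seven-membered carbocycle C1–C2–C3–C4–C5–C9–C8 is spanned from C5 to C1 by the lactone bridge O6–C7(=O), so that C1, C8, C9, C5, O6 and C7 form a δ-lactone locked as a boat. C5 is a bridgehead mixed ketal (OMe and lactone oxygen, a pseudo-ester) and also the γ-carbon of the enone C2(=O)–C3(allyl)=C4, while C1 is the bridgehead CH of a β-keto lactone. C2 and C5 are both at the ketone oxidation level and stand 1,4 to each other across C3=C4, a dissonant pattern. Of the four stereocentres, C1 and C5 are tied by the bridge. C8 (aryl) and C9 (methyl) are contiguous and trans on the two-carbon bridge, the aryl on the lactone side (cis to the C1 carboxyl on the carbocycle) and the methyl on the enone side. Fragile groups are the acylal lactone (opened by alkoxides, ionisable by acid and, being allylic to C3=C4, by zerovalent palladium), the β-keto lactone, the skipped allyl-enone diene and the electron-rich arene. The real difficulty is C1: in any open precursor with C2 as a ketone it is the α-carbon of a β-keto acid, which epimerises and decarboxylates, and the carboxyl-cis-to-aryl arrangement is not the one an equilibrium in the monocycle should favour. The key step exploits the fact that the carbocycle is the [3,3] product of a cis-dialkenylcyclopropane made of C3, C4 and C5: the Cope shift forms C1–C8 with cis geometry, and C2 and C5 emerge as two different enol derivatives, C5 already carrying the OMe of the target.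

## Logic of the disconnections

15 ⇒ 14. The C3–CH2 bond of the allyl group is cut (Stille coupling). The allyl group must come late because the key step needs a terminal alkyne, which leaves C3 with a hydrogen. The α-carbon of the enone is the one position that iodination followed by cross-coupling reaches regiospecifically. The forward step demands that palladium inserts into C–I faster than it ionises the allylic acylal.

14 ⇒ 13. The C3–I bond is cut (α-iodination of the enone). This removes only a handle and puts no demand on stereochemistry.

13 ⇒ 11 (through 12). The C3=C4 double bond is removed and C2 returns to the enol acetate that the key step delivers. C1 is a bridgehead, so the ketone can only be desaturated toward C4. The forward step must unmask the enol acetate without a free alkoxide, which would open the lactone.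

11 ⇒ 10. The O6–C5 bond and the C9–H bond are cut. The bicycle becomes a monocyclic cyclohepta-2,5-diene bearing a methyl enol ether and a tert-butyl ester. Forward, an oxocarbenium ion at C5 is captured across the ring by the carboxyl group, a kinetic closure that avoids any keto acid. The demand is that the carboxyl already stands cis to the aryl group and cannot epimerise, which holds because C2 is still an enol acetate.

10 ⇒ 4 + 8 (through 9). This is the key disconnection. In the numbering of 10 the bonds C1–C7 and C3–C4 are cut, which is a formal [4+3] between the 2-methoxydiene 4 (C4, C5, C6, C7) and the three-carbon vinylcarbene from 8 (C3, C2, C1). The seven-membered ring, both ketone-level carbons in differentiated form, and the C1/C7 stereocentres are all made in one operation from two achiral or racemic pieces. The forward step demands carbene transfer to the enol ether alkene of 4 only, a cis-cyclopropane, E geometry at both alkene termini, and catalyst control of the face.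

4 ⇒ 3 ⇒ 1 + 2. The terminal C=CH2 is cut back to the ester carbonyl (methylenation), then the trisubstituted alkene is cut (Wittig). The ester must be the methyl ester, because its OMe becomes the bridgehead OMe of 15.

8 ⇒ 7 ⇒ 6 ⇒ 5. The acetyl–O bond, then the alkynyl–carbinol C–C bond, then the central C–C bond of a tartrate (glycol cleavage) are cut. The tert-butyl ester is chosen because it is later expelled as isobutene under the acid that closes the lactone.

## Other disconnections considered

Alternative 1: The first idea is the biogenetic one. O6 is removed (retro-Baeyer–Villiger) and C1–C8 and C5–C9 are cut together. Forward, the cation from quinone monoketal A1 adds (E)-isoelemicin A2 in a cationic [5+2] cycloaddition to give bicyclo[3.2.1]octenedione A3, and Baeyer–Villiger migration of the methoxy-bearing bridgehead gives 15. It is the shortest route. The chosen plan is preferred for three reasons: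
- The cation from A1 is planar and achiral and A2 has no handle, so the absolute configuration would need a resolution.
- The same benzylic cation can close through oxygen to a dihydrobenzofuran ([3+2] mode), and the exo orientation of the aryl group needed in A3 has no evident control element.
- The peracid would have to select one of two ketones in the presence of an enone, an allyl group and an electron-rich arene.

Alternative 2: Only O6–C5 is cut, at the ketone level. Forward, the keto acid A4 would be made by conjugate addition and ring closure and then ketalised transannularly with methanol. In A4, C1 is the α-carbon of a β-keto acid. It epimerises freely, the carboxyl is expected to prefer the side trans to the aryl group (the opposite of what 15 needs), decarboxylation competes, and under equilibrium the open methyl ester competes with the pseudo-ester. The hardest stereochemical relationship would be left to an uncontrolled equilibrium, whereas the chosen plan sets it in a concerted step and locks it.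

Alternative 3: C1–C8 and C5–C9 are cut on a smaller bicycle. Forward, 6-methoxy-2H-pyran-2-one A5 and A2 would undergo a Diels–Alder reaction to the bridged lactone A6, whose CH=CH bridge would then be expanded by one carbon (dihalocarbene addition, ring opening, oxidation) to the enone bridge. An electron-rich diene is paired with an electron-rich styrene, so forcing conditions are expected, under which adducts of this type lose CO2. The ring expansion must also choose which allyl terminus receives the oxygen. The route is racemic and longer after the key step.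

Key step: step 6

Assumption: the sense of induction of the digold catalyst cannot be derived for this substrate pair. The (R)-ligand is written; the (S)-ligand is used instead if it delivers the mirror-image cyclopropane.

## Steps

Step 1
Reactants: 1 3,4,5-trimethoxybenzaldehyde; 2 methyl 2-(triphenyl-λ5-phosphanylidene)propanoate
Product: 3 methyl (2E)-2-methyl-3-(3,4,5-trimethoxyphenyl)prop-2-enoate
Conditions: toluene, 90 °C
Reagents that add atoms: none
Why: Wittig olefination with a stabilised ylide; reversible oxaphosphetane formation should give the E alkene (aryl trans to the ester).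

Step 2
Reactants: 3 methyl (2E)-2-methyl-3-(3,4,5-trimethoxyphenyl)prop-2-enoate
Product: 4 1,2,3-trimethoxy-5-[(1E)-3-methoxy-2-methylbuta-1,3-dien-1-yl]benzene
Conditions: Cp2TiMe2 (2.2 equiv), toluene, 65 °C, dark; filtration through basic alumina
Reagents that add atoms: dimethyltitanocene, C[Ti](C)(C1C=CC=C1)C1C=CC=C1
Why: Petasis methylenation of the ester carbonyl through Cp2Ti=CH2 and an oxatitanacyclobutane; the ester OMe becomes the enol ether OMe that ends as the bridgehead OMe, and the trisubstituted alkene is not touched.

Step 3
Reactants: 5 di-tert-butyl (2R,3R)-2,3-dihydroxybutanedioate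
Product: 6 tert-butyl oxoacetate
Conditions: H5IO6, Et2O, rt
Reagents that add atoms: none
Why: Malaprade glycol cleavage; each tartrate gives two molecules of the glyoxylate, used freshly.

Step 4
Reactants: 6 tert-butyl oxoacetate
Product: 7 tert-butyl 2-hydroxybut-3-ynoate (racemic)
Conditions: HC≡CMgBr, THF, −78 °C; aq NH4Cl
Reagents that add atoms: ethynylmagnesium bromide, C#C[Mg]Br
Why: Grignard addition to the aldehyde, which is far more electrophilic than the hindered tert-butyl ester; the new stereocentre is erased in step 6, so the racemate is used.

Step 5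
Reactants: 7 tert-butyl 2-hydroxybut-3-ynoate
Product: 8 tert-butyl 2-(acetyloxy)but-3-ynoate (racemic)
Conditions: Ac2O, pyridine, DMAP (cat.), CH2Cl2, 0 °C
Reagents that add atoms: acetic anhydride, CC(=O)OC(C)=O
Why: O-acylation of the secondary alcohol; low temperature keeps the acidic propargylic C–H from isomerising to the allene.

Step 6
Reactants: 4 1,2,3-trimethoxy-5-[(1E)-3-methoxy-2-methylbuta-1,3-dien-1-yl]benzene; 8 tert-butyl 2-(acetyloxy)but-3-ynoate
Product: 10 tert-butyl (1R,7R)-2-(acetyloxy)-5-methoxy-6-methyl-7-(3,4,5-trimethoxyphenyl)cyclohepta-2,5-diene-1-carboxylate, via cis-divinylcyclopropane 9 (not isolated)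
Conditions: (R)-DTBM-SEGPHOS(AuCl)2 (2.5 mol %), AgSbF6 (5 mol %), MeNO2, −25 °C to rt; 8 (1.5 equiv) added slowly
Reagents that add atoms: none
Why: Cationic monovalent gold activates the terminal alkyne of 8, the acetate carbonyl closes 5-exo-dig onto the internal carbon, and opening of the dioxolenium (1,2-acyloxy shift) gives the gold vinylcarbenoid AuCH–C(OAc)=CH–CO2tBu with the ester cis to OAc. The carbenoid is transferred to the 1,1-disubstituted methyl enol ether of 4, the more nucleophilic and less hindered of its two alkenes, closing the three-membered ring C3–C4–C5 as the cis-dialkenylcyclopropane 9 inside the chiral pocket of the digold catalyst. As a donor-substituted cis-divinylcyclopropane, 9 should undergo the Cope rearrangement at or below room temperature: C3–C5 breaks and C1–C7 forms, closing the seven-membered ring by a [3,3] shift through the boat transition state, the only one open to a cis-divinylcyclopropane. The closest known reaction type is the gold- or ruthenium-catalysed cyclopropanation of 1,3-dienes with propargyl carboxylates followed by Cope rearrangement (formal [4+3]), together with the enantioselective cyclopropanation by these carbenoids under bisphosphine digold chlorides. C1 and C7 are created together: both alkene termini carry their substituent (ester, aryl) trans to the cyclopropane, so both sit exo in the boat and end cis on the ring, which is the carboxyl-cis-to-aryl relationship of the target. Their absolute configuration is that of (1S,2R)-9, fixed by catalyst-controlled face selection at the enol ether and passed on stereospecifically by the concerted shift. The step needs 1,2- over 1,3-acyloxy shift (secured by the terminal alkyne), enol ether over styrenyl alkene (electronics and sterics) and the cis-cyclopropane (the usual preference of these carbenoids). C1 stays configurationally fixed afterwards because C2 leaves the step as an enol acetate and not as a ketone.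

Step 7
Reactants: 10 tert-butyl (1R,7R)-2-(acetyloxy)-5-methoxy-6-methyl-7-(3,4,5-trimethoxyphenyl)cyclohepta-2,5-diene-1-carboxylate
Product: 11 (1R,5R,8R,9R)-5-methoxy-9-methyl-7-oxo-8-(3,4,5-trimethoxyphenyl)-6-oxabicyclo[3.2.2]non-2-en-2-yl acetate
Conditions: TFA (5 equiv), 4 Å MS, CH2Cl2, −20 to 0 °C
Reagents that add atoms: none
Why: Protonation of the methyl enol ether at C6 gives an oxocarbenium ion at C5 that the carbonyl oxygen of the tert-butyl ester captures across the ring with loss of isobutene (acid-mediated addition of a carboxyl group to an enol ether, pseudo-ester formation). The bridge can only span the face on which the carboxyl already sits, so C5 follows C1. Protonation at C6 is reversible, and the epimer with methyl trans to aryl should win because the C8–C9 bond is eclipsed in the bicycle.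

Step 8
Reactants: 11 (1R,5R,8R,9R)-5-methoxy-9-methyl-7-oxo-8-(3,4,5-trimethoxyphenyl)-6-oxabicyclo[3.2.2]non-2-en-2-yl acetate
Product: 13 (1R,5R,8R,9R)-5-methoxy-9-methyl-8-(3,4,5-trimethoxyphenyl)-6-oxabicyclo[3.2.2]non-3-ene-2,7-dione, via tributyltin enolate 12 (not isolated)
Conditions: Bu3SnOMe (1.1 equiv), MeCN, rt; then Pd(OAc)2 (1.1 equiv), rt
Reagents that add atoms: none
Why: The tin methoxide takes the acetyl group and leaves the tin enolate, which transmetallates to Pd(OAc)2 and undergoes β-hydride elimination toward C4 (Saegusa–Ito-type oxidation, run on the tin enolate of an enol acetate). C1 is a bridgehead, so only C3–C4 can be desaturated, and no stereocentre is touched.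

Step 9
Reactants: 13 (1R,5R,8R,9R)-5-methoxy-9-methyl-8-(3,4,5-trimethoxyphenyl)-6-oxabicyclo[3.2.2]non-3-ene-2,7-dione
Product: 14 (1R,5S,8R,9R)-3-iodo-5-methoxy-9-methyl-8-(3,4,5-trimethoxyphenyl)-6-oxabicyclo[3.2.2]non-3-ene-2,7-dione
Conditions: I2 (2 equiv), pyridine–CH2Cl2 (1:1), 0 °C to rt
Reagents that add atoms: iodine, I-I
Why: α-Iodination of the enone by conjugate addition of pyridine at C4, iodination of the enolate at C3 and loss of pyridine (Baylis–Hillman-type sequence); I2/pyridine should not iodinate the arene, and the leaving group on C5 is not β to the enolate carbon.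

Step 10
Reactants: 14 (1R,5S,8R,9R)-3-iodo-5-methoxy-9-methyl-8-(3,4,5-trimethoxyphenyl)-6-oxabicyclo[3.2.2]non-3-ene-2,7-dione
Product: 15 (1R,5S,8R,9R)-5-methoxy-9-methyl-3-(prop-2-en-1-yl)-8-(3,4,5-trimethoxyphenyl)-6-oxabicyclo[3.2.2]non-3-ene-2,7-dione
Conditions: allylSnBu3 (1.5 equiv), Pd2(dba)3 (5 mol %), AsPh3 (20 mol %), CuI (10 mol %), NMP, rt
Reagents that add atoms: allyltributylstannane, C=CC[Sn](CCCC)(CCCC)CCCC
Why: Stille coupling of an α-iodoenone; oxidative addition into the C(sp2)–I bond at room temperature should outpace ionisation of the hindered tertiary allylic acylal, whose anti face is shielded by the C9 methyl group. AsPh3 and CuI speed the transmetallation.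

## Compound list

1 | 3,4,5-trimethoxybenzaldehyde | COc1cc(C=O)cc(OC)c1OC | starting material
2 | methyl 2-(triphenyl-λ5-phosphanylidene)propanoate | COC(=O)C(C)=P(c1ccccc1)(c1ccccc1)c1ccccc1 | starting material
3 | methyl (2E)-2-methyl-3-(3,4,5-trimethoxyphenyl)prop-2-enoate | COC(=O)/C(C)=C/c1cc(OC)c(OC)c(OC)c1 | intermediate
4 | 1,2,3-trimethoxy-5-[(1E)-3-methoxy-2-methylbuta-1,3-dien-1-yl]benzene | C=C(OC)/C(C)=C/c1cc(OC)c(OC)c(OC)c1 | intermediate
5 | di-tert-butyl (2R,3R)-2,3-dihydroxybutanedioate | CC(C)(C)OC(=O)[C@H](O)[C@@H](O)C(=O)OC(C)(C)C | starting material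
6 | tert-butyl oxoacetate | CC(C)(C)OC(=O)C=O | intermediate
7 | tert-butyl 2-hydroxybut-3-ynoate (racemic) | C#CC(O)C(=O)OC(C)(C)C | intermediate
8 | tert-butyl 2-(acetyloxy)but-3-ynoate (racemic) | C#CC(OC(C)=O)C(=O)OC(C)(C)C | intermediate
9 | tert-butyl (2Z)-3-(acetyloxy)-3-{(1S,2R)-2-methoxy-2-[(1E)-1-(3,4,5-trimethoxyphenyl)prop-1-en-2-yl]cyclopropyl}prop-2-enoate | CC(C)(C)OC(=O)/C=C(OC(C)=O)/[C@@H]1C[C@]1(OC)/C(C)=C/c1cc(OC)c(OC)c(OC)c1 | intermediate (not isolated)
10 | tert-butyl (1R,7R)-2-(acetyloxy)-5-methoxy-6-methyl-7-(3,4,5-trimethoxyphenyl)cyclohepta-2,5-diene-1-carboxylate | CC(C)(C)OC(=O)[C@@H]1[C@H](c2cc(OC)c(OC)c(OC)c2)C(C)=C(OC)CC=C1OC(C)=O | intermediate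
11 | (1R,5R,8R,9R)-5-methoxy-9-methyl-7-oxo-8-(3,4,5-trimethoxyphenyl)-6-oxabicyclo[3.2.2]non-2-en-2-yl acetate | CC(=O)OC1=CC[C@@]2(OC)OC(=O)[C@@H]1[C@H](c1cc(OC)c(OC)c(OC)c1)[C@H]2C | intermediate
12 | tributyl{[(1R,5R,8R,9R)-5-methoxy-9-methyl-7-oxo-8-(3,4,5-trimethoxyphenyl)-6-oxabicyclo[3.2.2]non-2-en-2-yl]oxy}stannane | CCCC[Sn](CCCC)(CCCC)OC1=CC[C@@]2(OC)OC(=O)[C@@H]1[C@H](c1cc(OC)c(OC)c(OC)c1)[C@H]2C | intermediate (not isolated)
13 | (1R,5R,8R,9R)-5-methoxy-9-methyl-8-(3,4,5-trimethoxyphenyl)-6-oxabicyclo[3.2.2]non-3-ene-2,7-dione | O=C1C=C[C@@]2(OC)OC(=O)[C@@H]1[C@H](c1cc(OC)c(OC)c(OC)c1)[C@H]2C | intermediate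
14 | (1R,5S,8R,9R)-3-iodo-5-methoxy-9-methyl-8-(3,4,5-trimethoxyphenyl)-6-oxabicyclo[3.2.2]non-3-ene-2,7-dione | O=C1C(I)=C[C@@]2(OC)OC(=O)[C@@H]1[C@H](c1cc(OC)c(OC)c(OC)c1)[C@H]2C | intermediate
15 | (1R,5S,8R,9R)-5-methoxy-9-methyl-3-(prop-2-en-1-yl)-8-(3,4,5-trimethoxyphenyl)-6-oxabicyclo[3.2.2]non-3-ene-2,7-dione | C=CCC1=C[C@@]2(OC)OC(=O)[C@@H](C1=O)[C@H](c1cc(OC)c(OC)c(OC)c1)[C@H]2C | target

## Step count and least certain steps

Total step count: 10. Longest linear sequence: 8 steps (steps 3 to 10, from 5); the branch from 1 runs through steps 1, 2 and 6 to 10.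

Step 6 (key step). Three things may go wrong:
- The zwitterion formed when the enol ether attacks the carbenoid may close to a five-membered ring (formal [3+2]) in place of the cyclopropane.
- The ester on the propargylic carbon may slow the acyloxy shift.
- The donor–acceptor cyclopropane may open heterolytically before the Cope shift, which would erode the enantiomeric purity and the cis relationship at C1/C7.

Fallback (resolution in place of catalyst control): from 4 and 8 the cascade is run with the achiral complex Ph3PAuCl/AgSbF6, or with [RuCl2(CO)3]2, a second catalyst family for the same carbene transfer. This gives 10 together with its mirror image, tert-butyl (1S,7S)-2-(acetyloxy)-5-methoxy-6-methyl-7-(3,4,5-trimethoxyphenyl)cyclohepta-2,5-diene-1-carboxylate F2, through 9 and the mirror-image (1R,2S)-cyclopropane F1. 10 is separated from F2 by preparative chromatography on a chiral stationary phase, and the route is rejoined at 10.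

Step 7. The oxocarbenium ion at C5 may be diverted before the carboxyl captures it: hydrolysis by adventitious water to the ketone, Friedel–Crafts attack by the ortho carbon of the arene, or tert-butylation of the arene by the released cation. Incomplete equilibration at C9 would leave the cis-methyl epimer. Fallback (unmasking and closure separated): from 10, TMSOTf/2,6-lutidine in CH2Cl2 at 0 °C converts the tert-butyl ester into the silyl ester, and buffered work-up gives (1R,7R)-2-(acetyloxy)-5-methoxy-6-methyl-7-(3,4,5-trimethoxyphenyl)cyclohepta-2,5-diene-1-carboxylic acid F3. F3 is closed with catalytic PPTS in CH2Cl2 over 4 Å MS under thermodynamic control, returning to 11.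

Step 8. The tin methoxide may transfer to the lactone carbonyl and open the acylal, and the palladium formed may ionise the allylic acylal of the product. Fallback (deacylation and dehydrogenation without tin or palladium): from 11, immobilised Candida antarctica lipase B with n-butanol in MTBE transfers the acetyl group and leaves (1R,5R,8R,9R)-5-methoxy-9-methyl-8-(3,4,5-trimethoxyphenyl)-6-oxabicyclo[3.2.2]nonane-2,7-dione F4. F4 can enolise only toward C3 and is dehydrogenated with IBX in DMSO at 60 °C, returning to 13.

Step 10. Zerovalent palladium may ionise the tertiary allylic acylal, or a palladium hydride may move the allyl double bond into conjugation. Fallback (no palladium): from 14, radical allylation of the Keck type with allyltributylstannane and AIBN in benzene at 80 °C gives 15 directly.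

## Further compounds

F1 | step 6 | tert-butyl (2Z)-3-(acetyloxy)-3-{(1R,2S)-2-methoxy-2-[(1E)-1-(3,4,5-trimethoxyphenyl)prop-1-en-2-yl]cyclopropyl}prop-2-enoate | CC(C)(C)OC(=O)/C=C(OC(C)=O)/[C@H]1C[C@@]1(OC)/C(C)=C/c1cc(OC)c(OC)c(OC)c1
F2 | step 6 | tert-butyl (1S,7S)-2-(acetyloxy)-5-methoxy-6-methyl-7-(3,4,5-trimethoxyphenyl)cyclohepta-2,5-diene-1-carboxylate | CC(C)(C)OC(=O)[C@H]1[C@@H](c2cc(OC)c(OC)c(OC)c2)C(C)=C(OC)CC=C1OC(C)=O
F3 | step 7 | (1R,7R)-2-(acetyloxy)-5-methoxy-6-methyl-7-(3,4,5-trimethoxyphenyl)cyclohepta-2,5-diene-1-carboxylic acid | OC(=O)[C@@H]1[C@H](c2cc(OC)c(OC)c(OC)c2)C(C)=C(OC)CC=C1OC(C)=O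
F4 | step 8 | (1R,5R,8R,9R)-5-methoxy-9-methyl-8-(3,4,5-trimethoxyphenyl)-6-oxabicyclo[3.2.2]nonane-2,7-dione | O=C1CC[C@@]2(OC)OC(=O)[C@@H]1[C@H](c1cc(OC)c(OC)c(OC)c1)[C@H]2C
F0 | step 10 | none | none
A1 | alternative 1 | 4,4,5-trimethoxy-2-(prop-2-en-1-yl)cyclohexa-2,5-dien-1-one | C=CCC1=CC(OC)(OC)C(OC)=CC1=O
A2 | alternative 1 | 1,2,3-trimethoxy-5-[(1E)-prop-1-en-1-yl]benzene | C/C=C/c1cc(OC)c(OC)c(OC)c1
A3 | alternative 1 | (1R,5R,6R,7R)-5-methoxy-6-methyl-3-(prop-2-en-1-yl)-7-(3,4,5-trimethoxyphenyl)bicyclo[3.2.1]oct-3-ene-2,8-dione | C=CCC1=C[C@@]2(OC)C(=O)[C@@H](C1=O)[C@H](c1cc(OC)c(OC)c(OC)c1)[C@H]2C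
A4 | alternative 2 | (1R,6R,7R)-6-methyl-2,5-dioxo-3-(prop-2-en-1-yl)-7-(3,4,5-trimethoxyphenyl)cyclohept-3-ene-1-carboxylic acid | OC(=O)[C@@H]1[C@H](c2cc(OC)c(OC)c(OC)c2)[C@@H](C)C(=O)C=C(CC=C)C1=O
A5 | alternative 3 | 6-methoxy-2H-pyran-2-one | COC1=CC=CC(=O)O1
A6 | alternative 3 | (1R,4S,7R,8R)-1-methoxy-7-methyl-8-(3,4,5-trimethoxyphenyl)-2-oxabicyclo[2.2.2]oct-5-en-3-one | C1=C[C@@]2(OC)OC(=O)[C@@H]1[C@H](c1cc(OC)c(OC)c(OC)c1)[C@H]2C
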